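**Strategy.** The C7 carbinol, flanked by the C6 and C8 ketones (isochromene numbering), is an acyloin, so the carbocycle is closed at C7–C8 by an enantioselective N-heterocyclic-carbene intramolecular aldehyde–ketone benzoin reaction instead of by oxidising a resorcinol. In one operation the C8 aldehyde of a preformed 4H-pyran adds as an acyl anion to the methyl ketone of a 2,3-dioxobutylidene chain on C4a, which closes the six-membered ring, sets the only stereocentre and completes the 6H-isochromene-6,8-dione chromophore. The precursor is an achiral 4-ylidene-4H-pyran-3-carbaldehyde built from kojic acid, whose ring supplies O2, C1, C3, C4, C4a and C8a.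

Key step: step 8

Assumption: the catalyst enantiomer is chosen to direct the acyl anion to the Si face of the C7 ketone (giving 7R); the step has no substrate stereocontrol, and both antipodes are commercially available.

**Step 1**
Reactants: 1 kojic acid
Product: 2 6-(hydroxymethyl)-4-oxo-4H-pyran-3-yl trifluoromethanesulfonate
Conditions: PhNTf2 (1.05 equiv), Et3N, DMF, 0 °C to rt
Reagents that add atoms: N-phenylbis(trifluoromethanesulfonimide), O=S(=O)(N(c1ccccc1)S(=O)(=O)C(F)(F)F)C(F)(F)F
Why: The acidic enolic 5-OH is deprotonated by Et3N and sulfonylated by PhNTf2, which leaves the neutral primary alcohol alone (chemoselective enol O-triflation).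

**Step 2**
Reactants: 2 6-(hydroxymethyl)-4-oxo-4H-pyran-3-yl trifluoromethanesulfonate
Product: 3 6-formyl-4-oxo-4H-pyran-3-yl trifluoromethanesulfonate
Conditions: Dess–Martin periodinane, CH2Cl2, 0 °C to rt
Reagents that add atoms: none
Why: Dess–Martin oxidation of the primary pyranylcarbinol to the aldehyde; the vinyl triflate and the pyranone are inert to the iodane.

**Step 3**
Reactants: 3 6-formyl-4-oxo-4H-pyran-3-yl trifluoromethanesulfonate
Product: 4 4-oxo-6-[(E)-3-oxoprop-1-en-1-yl]-4H-pyran-3-yl trifluoromethanesulfonate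
Conditions: Ph3P=CHCHO (1.0 equiv), toluene, rt to 50 °C
Reagents that add atoms: (triphenylphosphoranylidene)acetaldehyde, O=CC=P(c1ccccc1)(c1ccccc1)c1ccccc1
Why: Wittig olefination with the stabilised formylmethylene ylide should give the (E)-enal; the electron-poor heteroaryl aldehyde is far more reactive than the product enal, which limits double homologation.

**Step 4**
Reactants: 4 4-oxo-6-[(E)-3-oxoprop-1-en-1-yl]-4H-pyran-3-yl trifluoromethanesulfonate
Product: 5 6-[(E)-2-(1,3-dioxolan-2-yl)ethenyl]-4-oxo-4H-pyran-3-yl trifluoromethanesulfonate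
Conditions: TMSOCH2CH2OTMS, TMSOTf (5 mol%), CH2Cl2, −78 to −20 °C; pyridine quench
Reagents that add atoms: 1,2-bis(trimethylsilyloxy)ethane, C[Si](C)(C)OCCO[Si](C)(C)C
Why: Noyori acetalisation converts enals into 1,3-dioxolanes at low temperature without conjugate addition or E/Z scrambling, masking the enal from the acetylide and the carbene of later steps.

**Step 5**
Reactants: 5 6-[(E)-2-(1,3-dioxolan-2-yl)ethenyl]-4-oxo-4H-pyran-3-yl trifluoromethanesulfonate; 6 but-3-yn-2-ol (racemic)
Product: 8 (4Z)-6-[(E)-2-(1,3-dioxolan-2-yl)ethenyl]-4-(3-hydroxy-2-oxobutylidene)-4H-pyran-3-yl trifluoromethanesulfonate, via propargylic pyranol 7 (not isolated)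
Conditions: 6 (1.3 equiv), n-BuLi (2.6 equiv), THF, −78 to −20 °C; then 5, −78 °C; AcOH quench; then PPTS (cat.), THF/H2O, rt
Reagents that add atoms: water, O
Why: The hard lithium acetylide should add 1,2 to the pyranone carbonyl (the classical entry to 4-substituted pyrylium ions from 4-pyranones); mild acid then ionises the doubly vinylogous tertiary carbinol to a 4-alkynylpyrylium ion that is hydrated at the remote alkyne carbon (Meyer–Schuster rearrangement) to give the push–pull 4-acylmethylene-4H-pyran. The carbinol centre is racemic and is oxidised in step 6, and the ylidene geometry is mobile.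

**Step 6**
Reactants: 8 (4Z)-6-[(E)-2-(1,3-dioxolan-2-yl)ethenyl]-4-(3-hydroxy-2-oxobutylidene)-4H-pyran-3-yl trifluoromethanesulfonate
Product: 9 (4Z)-6-[(E)-2-(1,3-dioxolan-2-yl)ethenyl]-4-(2,3-dioxobutylidene)-4H-pyran-3-yl trifluoromethanesulfonate
Conditions: Dess–Martin periodinane, pyridine, CH2Cl2, 0 °C to rt
Reagents that add atoms: none
Why: Dess–Martin oxidation of the α-hydroxy ketone to the 1,2-dione; pyridine buffers the acetic acid so the dioxolane and the enol-ether ring should survive.

**Step 7**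
Reactants: 9 (4Z)-6-[(E)-2-(1,3-dioxolan-2-yl)ethenyl]-4-(2,3-dioxobutylidene)-4H-pyran-3-yl trifluoromethanesulfonate
Product: 10 (4Z)-6-[(E)-2-(1,3-dioxolan-2-yl)ethenyl]-4-(2,3-dioxobutylidene)-4H-pyran-3-carbaldehyde
Conditions: Pd(OAc)2 (5 mol%), dppp (5 mol%), CO (1 atm), Et3SiH (2 equiv), i-Pr2NEt, DMF, 60 °C
Reagents that add atoms: carbon monoxide, [C-]#[O+]
Why: Palladium-catalysed reductive carbonylation (formylation) of a vinyl triflate by oxidative addition, CO insertion and hydride transfer from the silane to the acyl-palladium; without a Lewis acid, Et3SiH should not reduce the dione or the acetal.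

**Step 8**
Reactants: 10 (4Z)-6-[(E)-2-(1,3-dioxolan-2-yl)ethenyl]-4-(2,3-dioxobutylidene)-4H-pyran-3-carbaldehyde
Product: 11 (7R)-3-[(E)-2-(1,3-dioxolan-2-yl)ethenyl]-7-hydroxy-7-methyl-6H-isochromene-6,8(7H)-dione
Conditions: cis-2-(pentafluorophenyl)-5a,10b-dihydro-4H,6H-indeno[2,1-b][1,2,4]triazolo[4,3-d][1,4]oxazinium tetrafluoroborate (10 mol%, enantiomer chosen for (7R)-11), Et3N (10 mol%), toluene, 4 Å MS, rt, Ar
Reagents that add atoms: none
Why: The carbene adds to the C8 aldehyde and proton transfer gives the Breslow enaminol, an acyl-anion equivalent that attacks the C7 methyl ketone intramolecularly; collapse of the adduct releases the carbene and leaves the C8 ketone beside the C7 tertiary alcohol. The closest known reaction is the enantioselective intramolecular crossed aldehyde–ketone benzoin cyclisation of keto-aldehydes to six-membered tertiary α-ketols with aminoindanol triazolium catalysts. The carbocycle C8–C8a–C4a–C5–C6–C7 closes in a 6-exo-trig mode. C7 is the only new stereocentre and is controlled by the catalyst alone, through a hydrogen-bonded transition state in which the indane shields one face of the enaminol so that the Si face of the ketone is attacked (7R). The step needs C7-over-C6 selectivity, secured because C7 is a non-conjugated α-keto carbonyl free to rotate into the attack trajectory whereas C6 is a deactivated vinylogous ester whose attack would need an in-plane five-ring closure, and aldehyde-over-dione selectivity for the carbene, secured by the reversibility of carbene–ketone adducts. The (4Z) geometry is reached by rotation about the push–pull exocyclic C4a=C5 bond, so any E isomer should be funnelled through the reactive form.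

**Step 9**
Reactants: 12 methyl 2,4-dihydroxy-6-methylbenzoate (methyl orsellinate)
Product: 13 methyl 2,4-bis(methoxymethoxy)-6-methylbenzoate
Conditions: NaH (2.5 equiv), MOMCl (2.6 equiv), DMF, 0 °C to rt
Reagents that add atoms: chloromethyl methyl ether, COCCl
Why: Williamson-type O-alkylation of both phenoxides; NaH is needed for the hydrogen-bonded ortho-hydroxyl.

**Step 10**
Reactants: 13 methyl 2,4-bis(methoxymethoxy)-6-methylbenzoate
Product: 14 2,4-bis(methoxymethoxy)-6-methylbenzoic acid
Conditions: KOH, MeOH/H2O, 80 °C; then cold 1 M HCl to pH 4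
Reagents that add atoms: potassium hydroxide, [K+].[OH-]
Why: Saponification of the hindered methyl ester at elevated temperature; MOM ethers are stable to base and should survive the brief cold acidification.

**Step 11**
Reactants: 11 (7R)-3-[(E)-2-(1,3-dioxolan-2-yl)ethenyl]-7-hydroxy-7-methyl-6H-isochromene-6,8(7H)-dione; 14 2,4-bis(methoxymethoxy)-6-methylbenzoic acid
Product: 16 (7R)-3-[(E)-2-(1,3-dioxolan-2-yl)ethenyl]-7-methyl-6,8-dioxo-7,8-dihydro-6H-isochromen-7-yl 2,4-bis(methoxymethoxy)-6-methylbenzoate, via acid chloride 15 (not isolated)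
Conditions: 14, 1-chloro-N,N,2-trimethylprop-1-en-1-amine (1.2 equiv), CH2Cl2, 0 °C to rt; then 11, DMAP (2 equiv), Et3N, CH2Cl2, rt to 40 °C
Reagents that add atoms: none
Why: Ghosez's reagent forms the acid chloride without HCl (MOM-safe), and DMAP-catalysed acylation through the N-acylpyridinium ion should esterify the tertiary α-ketol; C7 is quaternary and cannot epimerise, and tertiary amines cannot convert the pyran into a vinylogous pyridone.

**Step 12**
Reactants: 16 (7R)-3-[(E)-2-(1,3-dioxolan-2-yl)ethenyl]-7-methyl-6,8-dioxo-7,8-dihydro-6H-isochromen-7-yl 2,4-bis(methoxymethoxy)-6-methylbenzoate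
Product: 17 (7R)-7-methyl-6,8-dioxo-3-[(E)-3-oxoprop-1-en-1-yl]-7,8-dihydro-6H-isochromen-7-yl 2,4-dihydroxy-6-methylbenzoate (target, CNP0200982.1)
Conditions: TFA/H2O/CH2Cl2, 0 °C to rt
Reagents that add atoms: water, O
Why: Acid-catalysed hydrolysis of the dioxolane and both MOM acetals in one operation; the C7 ester cannot ionise (the cation would sit between two carbonyls), the hindered aryl ester resists hydrolysis, and the enal is released as the thermodynamic E isomer.

**Compound list**
1 | kojic acid, 5-hydroxy-2-(hydroxymethyl)-4H-pyran-4-one | O=c1cc(CO)occ1O | starting material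
2 | 6-(hydroxymethyl)-4-oxo-4H-pyran-3-yl trifluoromethanesulfonate | O=c1cc(CO)occ1OS(=O)(=O)C(F)(F)F | intermediate
3 | 6-formyl-4-oxo-4H-pyran-3-yl trifluoromethanesulfonate | O=Cc1cc(=O)c(OS(=O)(=O)C(F)(F)F)co1 | intermediate
4 | 4-oxo-6-[(E)-3-oxoprop-1-en-1-yl]-4H-pyran-3-yl trifluoromethanesulfonate | O=C/C=C/c1cc(=O)c(OS(=O)(=O)C(F)(F)F)co1 | intermediate
5 | 6-[(E)-2-(1,3-dioxolan-2-yl)ethenyl]-4-oxo-4H-pyran-3-yl trifluoromethanesulfonate | O=c1cc(/C=C/C2OCCO2)occ1OS(=O)(=O)C(F)(F)F | intermediate
6 | but-3-yn-2-ol (racemic) | CC(O)C#C | starting material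
7 | 6-[(E)-2-(1,3-dioxolan-2-yl)ethenyl]-4-hydroxy-4-(3-hydroxybut-1-yn-1-yl)-4H-pyran-3-yl trifluoromethanesulfonate (mixture of diastereomers) | CC(O)C#CC1(O)C=C(/C=C/C2OCCO2)OC=C1OS(=O)(=O)C(F)(F)F | intermediate (not isolated)
8 | (4Z)-6-[(E)-2-(1,3-dioxolan-2-yl)ethenyl]-4-(3-hydroxy-2-oxobutylidene)-4H-pyran-3-yl trifluoromethanesulfonate (racemic carbinol; ylidene isomers interconvert) | CC(O)C(=O)/C=C1/C=C(/C=C/C2OCCO2)OC=C1OS(=O)(=O)C(F)(F)F | intermediate
9 | (4Z)-6-[(E)-2-(1,3-dioxolan-2-yl)ethenyl]-4-(2,3-dioxobutylidene)-4H-pyran-3-yl trifluoromethanesulfonate | CC(=O)C(=O)/C=C1/C=C(/C=C/C2OCCO2)OC=C1OS(=O)(=O)C(F)(F)F | intermediate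
10 | (4Z)-6-[(E)-2-(1,3-dioxolan-2-yl)ethenyl]-4-(2,3-dioxobutylidene)-4H-pyran-3-carbaldehyde | CC(=O)C(=O)/C=C1/C=C(/C=C/C2OCCO2)OC=C1C=O | intermediate
11 | (7R)-3-[(E)-2-(1,3-dioxolan-2-yl)ethenyl]-7-hydroxy-7-methyl-6H-isochromene-6,8(7H)-dione | O[C@]1(C)C(=O)C=C2C=C(/C=C/C3OCCO3)OC=C2C1=O | intermediate
12 | methyl 2,4-dihydroxy-6-methylbenzoate (methyl orsellinate) | COC(=O)c1c(C)cc(O)cc1O | starting material
13 | methyl 2,4-bis(methoxymethoxy)-6-methylbenzoate | COCOc1cc(C)c(C(=O)OC)c(OCOC)c1 | intermediate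
14 | 2,4-bis(methoxymethoxy)-6-methylbenzoic acid | COCOc1cc(C)c(C(=O)O)c(OCOC)c1 | intermediate
15 | 2,4-bis(methoxymethoxy)-6-methylbenzoyl chloride | COCOc1cc(C)c(C(=O)Cl)c(OCOC)c1 | intermediate (not isolated)
16 | (7R)-3-[(E)-2-(1,3-dioxolan-2-yl)ethenyl]-7-methyl-6,8-dioxo-7,8-dihydro-6H-isochromen-7-yl 2,4-bis(methoxymethoxy)-6-methylbenzoate | COCOc1cc(C)c(C(=O)O[C@]2(C)C(=O)C=C3C=C(/C=C/C4OCCO4)OC=C3C2=O)c(OCOC)c1 | intermediate
17 | (7R)-7-methyl-6,8-dioxo-3-[(E)-3-oxoprop-1-en-1-yl]-7,8-dihydro-6H-isochromen-7-yl 2,4-dihydroxy-6-methylbenzoate | Cc1cc(O)cc(O)c1C(=O)O[C@]1(C)C(=O)C=C2C=C(/C=C/C=O)OC=C2C1=O | target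

**Step count.** Total: 12 steps. Longest linear sequence: 10 steps (steps 1 to 8, 11 and 12).

**Steps most likely to fail**

Step 8. The carbene may be diverted into unproductive addition to the 1,2-dione or into β-protonation of the Breslow intermediate, or the facial selectivity at C7 may be poor. The fallback sets out from 8 and returns at 11. Compound 8 would be formylated under the conditions of step 7 (with a weaker base) to (4Z)-6-[(E)-2-(1,3-dioxolan-2-yl)ethenyl]-4-(3-hydroxy-2-oxobutylidene)-4H-pyran-3-carbaldehyde F1. A direct intramolecular aldol through a zinc enediolate (dinuclear zinc–ProPhenol-type catalyst) would then join C7 to the C8 aldehyde and give the diol (7S,8RS)-3-[(E)-2-(1,3-dioxolan-2-yl)ethenyl]-7,8-dihydroxy-7-methyl-7,8-dihydro-6H-isochromen-6-one F2 (same spatial arrangement at C7 as in 11; the descriptor changes with CIP priorities). Chemoselective MnO2 oxidation of the allylic secondary C8 hydroxyl would give 11; if the enantiomeric purity were insufficient it would be raised by preparative chromatography on a chiral phase at this stage.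

Step 5. The acetylide may add in conjugate fashion at the unsubstituted C2 of the pyranone with ring opening, or attack the sulfonyl sulfur, or the carbinol may not rearrange cleanly. The fallback sets out from 5 and returns at 9. Thionation of 5 with Lawesson's reagent would give 6-[(E)-2-(1,3-dioxolan-2-yl)ethenyl]-4-thioxo-4H-pyran-3-yl trifluoromethanesulfonate F3. S-Alkylation with commercial 1-bromobutane-2,3-dione would give 4-[(2,3-dioxobutyl)sulfanyl]-2-[(E)-2-(1,3-dioxolan-2-yl)ethenyl]-5-(trifluoromethanesulfonyloxy)pyrylium bromide F4. Eschenmoser sulfide contraction (PPh3, Et3N) would then form the C4 ylidene bond regiospecifically and deliver 9 directly.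

Step 11. Acylation of the hindered tertiary α-ketol by a di-ortho-substituted aroyl chloride may be slower than base-induced acyloin rearrangement of 11 or amine addition at C1. The fallback sets out from 11 and returns at 17. Commercial 2,4-dihydroxy-6-methylbenzoic acid would be condensed with acetone (TFAA, TFA) to 7-hydroxy-2,2,5-trimethyl-4H-1,3-benzodioxin-4-one F5 and protected (MOMCl, i-Pr2NEt) as 7-(methoxymethoxy)-2,2,5-trimethyl-4H-1,3-benzodioxin-4-one F6. Irradiation of F6 (300 nm, CH2Cl2) in the presence of 11 would generate the unhindered quinoketene, which the tertiary alcohol should trap under neutral conditions to give (7R)-3-[(E)-2-(1,3-dioxolan-2-yl)ethenyl]-7-methyl-6,8-dioxo-7,8-dihydro-6H-isochromen-7-yl 2-hydroxy-4-(methoxymethoxy)-6-methylbenzoate F7. The conditions of step 12 would then give 17.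

**Further compounds**
F1 | step 8 | (4Z)-6-[(E)-2-(1,3-dioxolan-2-yl)ethenyl]-4-(3-hydroxy-2-oxobutylidene)-4H-pyran-3-carbaldehyde | CC(O)C(=O)/C=C1/C=C(/C=C/C2OCCO2)OC=C1C=O
F2 | step 8 | (7S,8RS)-3-[(E)-2-(1,3-dioxolan-2-yl)ethenyl]-7,8-dihydroxy-7-methyl-7,8-dihydro-6H-isochromen-6-one | O[C@]1(C)C(=O)C=C2C=C(/C=C/C3OCCO3)OC=C2C1O
F3 | step 5 | 6-[(E)-2-(1,3-dioxolan-2-yl)ethenyl]-4-thioxo-4H-pyran-3-yl trifluoromethanesulfonate | S=c1cc(/C=C/C2OCCO2)occ1OS(=O)(=O)C(F)(F)F
F4 | step 5 | 4-[(2,3-dioxobutyl)sulfanyl]-2-[(E)-2-(1,3-dioxolan-2-yl)ethenyl]-5-(trifluoromethanesulfonyloxy)pyrylium bromide | CC(=O)C(=O)CSc1cc(/C=C/C2OCCO2)[o+]cc1OS(=O)(=O)C(F)(F)F.[Br-]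
F5 | step 11 | 7-hydroxy-2,2,5-trimethyl-4H-1,3-benzodioxin-4-one | Cc1cc(O)cc2OC(C)(C)OC(=O)c12
F6 | step 11 | 7-(methoxymethoxy)-2,2,5-trimethyl-4H-1,3-benzodioxin-4-one | COCOc1cc(C)c2C(=O)OC(C)(C)Oc2c1
F7 | step 11 | (7R)-3-[(E)-2-(1,3-dioxolan-2-yl)ethenyl]-7-methyl-6,8-dioxo-7,8-dihydro-6H-isochromen-7-yl 2-hydroxy-4-(methoxymethoxy)-6-methylbenzoate | COCOc1cc(C)c(C(=O)O[C@]2(C)C(=O)C=C3C=C(/C=C/C4OCCO4)OC=C3C2=O)c(O)c1
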